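**Retrosynthetic overview**
1. Target 22 ⇒ diol 18 by two acylations. The cyclopentenone (ring A) ⇒ intramolecular aldol condensation of 1,4-diketone 17, which is carried in masked form as bis-enol ether 16.
2. The seven-membered ring (ring B), with C7–C11 and C8–O, ⇒ one-carbon ring expansion of the six-membered vinylogous ester 9. The CH2Br2 carbon becomes C7; the ring-expanded enolate is captured by acetone and then reduced.
3. 9 ⇒ 1,3-dione 8 (O-cyclisation onto the butynyl chain decides which carbonyl stays a ketone) ⇒ epoxy ketone 7 ⇒ enone 6 ⇒ ketone 4.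
4. 4 ⇒ cyclohexenone + Me2Zn + 1-bromobut-2-yne. Catalytic asymmetric conjugate addition sets C10 and enolate alkylation sets C1.
5. Ring order: purchased six-membered ring → furanoid lock → seven-membered ring B → five-membered ring A.

Assumption: atoms are referred to by guaiane numbering (C1–C15), and the (S,R,R) ligand enantiomer is taken to be the one that delivers the 3S conjugate adduct (otherwise its mirror image is used).

**Step 1**
Reactants: 1 cyclohex-2-en-1-one; 2 1-bromobut-2-yne
Product: 4 (2R,3S)-2-(but-2-yn-1-yl)-3-methylcyclohexan-1-one, via methylzinc enolate 3 (not isolated)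
Conditions: Me2Zn, Cu(OTf)2 (1 mol %), (S,R,R)-BINOL bis(1-phenylethyl)amine phosphoramidite (2 mol %), toluene, −30 °C; then 2, DMPU, 0 °C to rt
Reagents that add atoms: dimethylzinc C[Zn]C
Why: Copper-catalysed asymmetric conjugate addition of Me2Zn under phosphoramidite control (typically above 95% ee on cyclohexenone) fixes C10 as S, and the zinc enolate is alkylated by the reactive propargylic bromide on the face opposite to the new methyl group, giving the trans-2,3 product (tandem conjugate addition–enolate alkylation).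

**Step 2**
Reactants: 4 (2R,3S)-2-(but-2-yn-1-yl)-3-methylcyclohexan-1-one
Product: 6 (5S,6R)-6-(but-2-yn-1-yl)-5-methylcyclohex-2-en-1-one, via kinetic lithium enolate 5 (not isolated)
Conditions: LiN(i-Pr)2, THF, −78 °C; then PhS(Cl)=N-t-Bu, −78 °C
Reagents that add atoms: none
Why: LiN(i-Pr)2 deprotonates the unhindered ring methylene rather than the tertiary α-position, and the enolate is dehydrogenated by the sulfinimidoyl chloride through S-attack and syn elimination (Mukaiyama one-pot ketone dehydrogenation), leaving both stereocentres untouched.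

**Step 3**
Reactants: 6 (5S,6R)-6-(but-2-yn-1-yl)-5-methylcyclohex-2-en-1-one
Product: 7 (1S,3R,4S,6S)-3-(but-2-yn-1-yl)-4-methyl-7-oxabicyclo[4.1.0]heptan-2-one
Conditions: 30% H2O2, NaOH (cat.), MeOH, 0 °C
Reagents that add atoms: hydrogen peroxide OO
Why: In this Weitz–Scheffer nucleophilic epoxidation, hydroperoxide adds axially to the enone β-carbon anti to the ring methyl group and closes to the epoxide, whose two new centres are erased in step 4, while the isolated alkyne is inert to alkaline H2O2.

**Step 4**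
Reactants: 7 (1S,3R,4S,6S)-3-(but-2-yn-1-yl)-4-methyl-7-oxabicyclo[4.1.0]heptan-2-one
Product: 8 (4R,5S)-4-(but-2-yn-1-yl)-5-methylcyclohexane-1,3-dione
Conditions: Pd(PPh3)4 (3 mol %), dppe (3 mol %), toluene, 80 °C
Reagents that add atoms: none
Why: Zerovalent palladium opens the Cα–O bond of the α,β-epoxy ketone, and β-hydride elimination with tautomerisation gives the 1,3-diketone (palladium-catalysed epoxy ketone to β-diketone isomerisation), C10 being untouched and C1 held trans by equilibration.

**Step 5**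
Reactants: 8 (4R,5S)-4-(but-2-yn-1-yl)-5-methylcyclohexane-1,3-dione
Product: 9 (2Z,3aR,4S)-2-ethylidene-4-methyl-3,3a,4,5-tetrahydro-1-benzofuran-6(2H)-one
Conditions: AuCl (5 mol %), K2CO3 (10 mol %), MeCN, rt
Reagents that add atoms: none
Why: The dione is a vinylogous carboxylic acid and cycloisomerises like a γ-alkynoic acid, only the oxygen of the carbonyl next to the equatorial side chain being able to reach the gold-activated alkyne in a 5-exo-dig anti addition, which locks that carbonyl (C5) as an enol ether, leaves C8 as the only ketone and masks the future C3 ketone.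

**Step 6**
Reactants: 9 (2Z,3aR,4S)-2-ethylidene-4-methyl-3,3a,4,5-tetrahydro-1-benzofuran-6(2H)-one; 10 dibromomethane; 11 acetone
Product: 16 (2Z,3aR,4S,6R,7S)-2-ethylidene-7-(2-hydroxypropan-2-yl)-4-methyl-3,3a,4,5,6,7-hexahydro-2H-cyclohepta[b]furan-6-ol, via dibromomethyl alkoxide 12 (not isolated), via β-oxido carbenoid 13 (not isolated), via ring-expanded dienolate 14 (not isolated), via lithium aldolate 15 (not isolated)
Conditions: 10, LiN(i-Pr)2, THF, −90 °C; 9; n-BuLi, −90 to −30 °C; 11, −78 °C; LiBH(s-Bu)3, −78 °C; H2O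
Reagents that add atoms: none
Why: Proposed new method: LiCHBr2 adds 1,2 to the only ketone of 9, Br–Li exchange turns alkoxide 12 into β-oxido carbenoid 13, and loss of LiBr is accompanied by a 1,2-shift of the electron-rich alkenyl carbon C6 (a better migrating group than the C9 methylene), so the CH2Br2 carbon is inserted as C7 and emerges as the nucleophilic α-carbon of dienolate 14, which attacks acetone on the face opposite to the folded C10 flap (C10 methyl pseudo-equatorial) to set C7, after which the bulky hydride attacks aldolate 15 anti to the new C7 substituent and to the C10 methyl group to give the cis C7/C8 pair; the closest known reaction type is the dibromomethyllithium (β-oxido carbenoid) one-carbon ring enlargement of simple cycloalkanones, which has not been shown on a vinylogous ester with alkenyl migration nor coupled in the same flask with a ketone aldol capture.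

**Step 7**
Reactants: 16 (2Z,3aR,4S,6R,7S)-2-ethylidene-7-(2-hydroxypropan-2-yl)-4-methyl-3,3a,4,5,6,7-hexahydro-2H-cyclohepta[b]furan-6-ol
Product: 18 (5S,6R,8S,8aR)-6-hydroxy-5-(2-hydroxypropan-2-yl)-3,8-dimethyl-4,5,6,7,8,8a-hexahydroazulen-2(1H)-one, via 1,4-diketone 17 (not isolated)
Conditions: Amberlyst 15, THF–H2O 10:1, rt; filter; KOH (0.5 equiv), MeOH, 45 °C
Reagents that add atoms: water O
Why: Mild acid hydrolysis of the two enol ether functions (one molecule of water) unmasks the 1,4-diketone, and hydroxide then drives the intramolecular aldol condensation of the ethyl ketone onto the ring ketone to the tetrasubstituted cyclopentenone, the only irreversible outlet, with C1 settling trans to the C10 methyl group through the dienolate and C7, C8 and C10 not being enolisable.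

**Step 8**
Reactants: 18 (5S,6R,8S,8aR)-6-hydroxy-5-(2-hydroxypropan-2-yl)-3,8-dimethyl-4,5,6,7,8,8a-hexahydroazulen-2(1H)-one; 19 2-methylpropanoyl chloride; 20 acetic anhydride
Product: 22 (5S,6R,8S,8aR)-5-(2-acetoxypropan-2-yl)-3,8-dimethyl-2-oxo-1,2,4,5,6,7,8,8a-octahydroazulen-6-yl 2-methylpropanoate, via C8 isobutyrate 21 (not isolated)
Conditions: 19 (1.1 equiv), Et3N, DMAP, CH2Cl2, 0 °C; then 20 (5 equiv), DMAP (0.5 equiv), 40 °C
Reagents that add atoms: none
Why: DMAP-catalysed acylation by the acyl chloride is much faster at the secondary C8 hydroxyl than at the tertiary one, after which excess Ac2O under Steglich DMAP catalysis acetylates the remaining tertiary alcohol, no stereocentre being touched.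

**Compound list**
1 | cyclohex-2-en-1-one | O=C1C=CCCC1 | starting material
2 | 1-bromobut-2-yne | CC#CCBr | starting material
3 | methylzinc (3S)-3-methylcyclohex-1-en-1-olate | C[Zn]OC1=C[C@@H](C)CCC1 | intermediate
4 | (2R,3S)-2-(but-2-yn-1-yl)-3-methylcyclohexan-1-one | CC#CC[C@@H]1[C@@H](C)CCCC1=O | intermediate
5 | lithium (5S,6R)-6-(but-2-yn-1-yl)-5-methylcyclohex-1-en-1-olate | CC#CC[C@@H]1[C@@H](C)CCC=C1O[Li] | intermediate
6 | (5S,6R)-6-(but-2-yn-1-yl)-5-methylcyclohex-2-en-1-one | CC#CC[C@@H]1[C@@H](C)CC=CC1=O | intermediate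
7 | (1S,3R,4S,6S)-3-(but-2-yn-1-yl)-4-methyl-7-oxabicyclo[4.1.0]heptan-2-one (epoxide anti to the methyl group) | CC#CC[C@@H]1[C@@H](C)C[C@@H]2O[C@@H]2C1=O | intermediate
8 | (4R,5S)-4-(but-2-yn-1-yl)-5-methylcyclohexane-1,3-dione | CC#CC[C@@H]1[C@@H](C)CC(=O)CC1=O | intermediate
9 | (2Z,3aR,4S)-2-ethylidene-4-methyl-3,3a,4,5-tetrahydro-1-benzofuran-6(2H)-one | C/C=C1/C[C@@H]2[C@@H](C)CC(=O)C=C2O1 | intermediate
10 | dibromomethane | BrCBr | starting material
11 | acetone | CC(C)=O | starting material
12 | lithium (2Z,3aR,4S)-6-(dibromomethyl)-2-ethylidene-4-methyl-2,3,3a,4,5,6-hexahydro-1-benzofuran-6-olate (carbinol epimers) | C/C=C1/C[C@@H]2[C@@H](C)CC(O[Li])(C(Br)Br)C=C2O1 | intermediate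
13 | lithium (2Z,3aR,4S)-6-[bromo(lithio)methyl]-2-ethylidene-4-methyl-2,3,3a,4,5,6-hexahydro-1-benzofuran-6-olate | C/C=C1/C[C@@H]2[C@@H](C)CC(O[Li])(C([Li])Br)C=C2O1 | intermediate
14 | lithium (2Z,3aR,4S)-2-ethylidene-4-methyl-3,3a,4,5-tetrahydro-2H-cyclohepta[b]furan-6-olate | C/C=C1/C[C@@H]2[C@@H](C)CC(O[Li])=CC=C2O1 | intermediate
15 | lithium 2-[(2Z,3aR,4S,7R)-2-ethylidene-4-methyl-6-oxo-3,3a,4,5,6,7-hexahydro-2H-cyclohepta[b]furan-7-yl]propan-2-olate | C/C=C1/C[C@@H]2[C@@H](C)CC(=O)[C@@H](C(C)(C)O[Li])C=C2O1 | intermediate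
16 | (2Z,3aR,4S,6R,7S)-2-ethylidene-7-(2-hydroxypropan-2-yl)-4-methyl-3,3a,4,5,6,7-hexahydro-2H-cyclohepta[b]furan-6-ol | C/C=C1/C[C@@H]2[C@@H](C)C[C@@H](O)[C@@H](C(C)(C)O)C=C2O1 | intermediate
17 | (2R,3S,5R,6S)-5-hydroxy-6-(2-hydroxypropan-2-yl)-3-methyl-2-(2-oxobutyl)cycloheptan-1-one | CCC(=O)C[C@@H]1[C@@H](C)C[C@@H](O)[C@@H](C(C)(C)O)CC1=O | intermediate
18 | (5S,6R,8S,8aR)-6-hydroxy-5-(2-hydroxypropan-2-yl)-3,8-dimethyl-4,5,6,7,8,8a-hexahydroazulen-2(1H)-one | CC(C)(O)[C@H]1CC2=C(C)C(=O)C[C@@H]2[C@@H](C)C[C@H]1O | intermediate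
19 | 2-methylpropanoyl chloride | CC(C)C(=O)Cl | starting material
20 | acetic anhydride | CC(=O)OC(C)=O | starting material
21 | (5S,6R,8S,8aR)-5-(2-hydroxypropan-2-yl)-3,8-dimethyl-2-oxo-1,2,4,5,6,7,8,8a-octahydroazulen-6-yl 2-methylpropanoate | CC(C)(O)[C@H]1CC2=C(C)C(=O)C[C@@H]2[C@@H](C)C[C@H]1OC(=O)C(C)C | intermediate
22 | (5S,6R,8S,8aR)-5-(2-acetoxypropan-2-yl)-3,8-dimethyl-2-oxo-1,2,4,5,6,7,8,8a-octahydroazulen-6-yl 2-methylpropanoate | CC(=O)OC(C)(C)[C@H]1CC2=C(C)C(=O)C[C@@H]2[C@@H](C)C[C@H]1OC(=O)C(C)C | target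

Total step count: 8. Longest linear sequence: 8.

**Steps most likely to fail**

Step 6 (the proposed new step). The risks are retro-addition or enolisation instead of 1,2-addition, migration of C9 instead of C6, proton transfer to acetone, and only modest facial control at C7. The fallback uses known chemistry, sets out from 9 and comes back at 16.
- Lithiated ethyl diazoacetate (LiN(i-Pr)2, THF, −78 °C) adds to the ketone of 9 to give the α-diazo-β-hydroxy ester F1.
- Rh2(OAc)4 in CH2Cl2 expels nitrogen, with the well-known 1,2-shift of the alkenyl group of such carbinols, giving the ring-expanded β-keto ester F2.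
- NaBH4 in MeOH at −40 °C reduces F2, whose C7 centre is labile, to the cis β-hydroxy ester F3.
- Excess MeMgBr with CeCl3 converts the ester of F3 into the tertiary carbinol, which is 16.

Step 5. The risks are C-cyclisation of the central carbon (Conia-ene mode) or drift of the exocyclic enol ether to an aromatic furan. The fallback gives up the tethered lock, sets out from 8 and comes back at 17.
- Isobutanol with catalytic TsOH under water removal gives both vinylogous esters.
- The isomer with the alkoxy group next to the side chain, 3-isobutoxy-4-butynyl enone F4, is separated. The other isomer is hydrolysed back to 8 and recycled.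
- The conditions of step 6 take F4 to the ring-expanded enol ether diol F5.
- Ph3PAuNTf2 with TsOH in wet dioxane hydrolyses the enol ether of F5 and hydrates the alkyne with help from the freed C5 ketone, giving 17.

Step 7. The risks are that the free C8 hydroxyl ties up the C5 ketone as a bridged hemiketal, that a furan forms, or that the condensation to the tetrasubstituted enone is sluggish. The fallback changes the order of events, sets out from 16 and comes back at 21.
- 19, Et3N and DMAP first acylate the C8 hydroxyl to give the enol ether isobutyrate F6.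
- Amberlyst 15 in wet THF gives the diketone isobutyrate F7.
- Non-nucleophilic DBU in warm toluene closes ring A directly to 21, which is acetylated as in the second half of step 8.

**Further compounds**
F1 | step 6 | ethyl 2-diazo-2-[(2Z,3aR,4S)-2-ethylidene-6-hydroxy-4-methyl-2,3,3a,4,5,6-hexahydro-1-benzofuran-6-yl]acetate | C/C=C1/C[C@@H]2[C@@H](C)CC(O)(C(=[N+]=[N-])C(=O)OCC)C=C2O1
F2 | step 6 | ethyl (2Z,3aR,4S)-2-ethylidene-4-methyl-6-oxo-3,3a,4,5,6,7-hexahydro-2H-cyclohepta[b]furan-7-carboxylate (C7 labile) | C/C=C1/C[C@@H]2[C@@H](C)CC(=O)C(C(=O)OCC)C=C2O1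
F3 | step 6 | ethyl (2Z,3aR,4S,6R,7S)-2-ethylidene-6-hydroxy-4-methyl-3,3a,4,5,6,7-hexahydro-2H-cyclohepta[b]furan-7-carboxylate | C/C=C1/C[C@@H]2[C@@H](C)C[C@@H](O)[C@@H](C(=O)OCC)C=C2O1
F4 | step 5 | (4R,5S)-4-(but-2-yn-1-yl)-5-methyl-3-(2-methylpropoxy)cyclohex-2-en-1-one | CC#CC[C@@H]1[C@@H](C)CC(=O)C=C1OCC(C)C
F5 | step 5 | (1R,2S,5R,6S)-5-(but-2-yn-1-yl)-2-(2-hydroxypropan-2-yl)-6-methyl-4-(2-methylpropoxy)cyclohept-3-en-1-ol | CC#CC[C@@H]1[C@@H](C)C[C@@H](O)[C@@H](C(C)(C)O)C=C1OCC(C)C
F6 | step 7 | (2Z,3aR,4S,6R,7S)-2-ethylidene-7-(2-hydroxypropan-2-yl)-4-methyl-3,3a,4,5,6,7-hexahydro-2H-cyclohepta[b]furan-6-yl 2-methylpropanoate | C/C=C1/C[C@@H]2[C@@H](C)C[C@@H](OC(=O)C(C)C)[C@@H](C(C)(C)O)C=C2O1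
F7 | step 7 | (1R,2S,5R,6S)-2-(2-hydroxypropan-2-yl)-6-methyl-4-oxo-5-(2-oxobutyl)cycloheptyl 2-methylpropanoate | CCC(=O)C[C@@H]1[C@@H](C)C[C@@H](OC(=O)C(C)C)[C@@H](C(C)(C)O)CC1=O
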